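Two questions stand on the next flask, and behind them one decision: is the maple charge worth running as written, with 5.20 M of partner for 37 h?

common to all: starting material 0.500 M

| charge | partner | time |
|---|---|---|
| birch | 1.50 M |  |
| oak | 3.00 M |  |
| maple | 5.20 M | 37 h |

| run | time / h | [product] / M |
|---|---|---|
| birch run | 6.2 | 0.133 |
| birch run | 12 | 0.184 |
| birch run | 18 | 0.200 |
| birch run | 25 | 0.236 |
| birch run | 31 | 0.223 |
| birch run | 37 | 0.246 |
| oak run | 6.2 | 0.204 |
| oak run | 12 | 0.271 |
| oak run | 18 | 0.310 |
| oak run | 25 | 0.312 |
| oak run | 31 | 0.311 |
| oak run | 37 | 0.318 |

(readings scatter by 0.005 M)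

* reaction order in [partner] at the outset, round the charge of the birch run, defined at two percent of the starting material turned into product
* product in the maple run at 37 h, as a share of the starting material charged

- Overall: starting material + partner -> product.
- Constant volume, constant temperature.
- "The second partner" is partner.
- An order is taken over about fifteen percent of the charge, up and down.

The time can stay. Oak product reads 0.310 M at 18 h and 0.318 M at 37 h, a rise of 0.00800 M against a scatter of 0.005 M.

The partner charge needs a number that carries from flask to flask, so look for what stays nearly constant. Let P be the mean product from 25 h on, and let S and R be the charges of starting material and partner. The end quotient Q is P/((S−P)(R−P)), product over what the overall equation leaves of each charge. I treat it as a reading and claim no more for it.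

Birch gives P = 0.235 M and Q = 0.701 L mol⁻¹. Oak gives P = 0.314 M and Q = 0.627 L mol⁻¹. So twice the partner moves Q little. I freeze their mean, 0.664 L mol⁻¹, as the end quotient.

Starting material is the limiting reagent in maple, at 0.500 M against 5.20 M. Solving Q for maple gives 0.381 M, which is 76.2% of the charge and 0.0670 M above oak. That gain is worth a run, so I would charge maple as written.

The forecast says 75%, a little below my figure, and gives an order of 0.75. Its ground for the yield is “Maple should be at equilibrium by 37 h”.

The maple flask gives 76.8% at 37 h, and the order in partner at the outset, round the birch charge, is 0.68.

    starting material ⇌ intermediate + by-product (0.6120 h⁻¹, 7.488 L mol⁻¹ h⁻¹)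
    intermediate + partner → product (0.1897 L mol⁻¹ h⁻¹)
    partner → lost reagent (0.06012 h⁻¹)
    2 starting material → homo dimer (0.1040 L mol⁻¹ h⁻¹)

The fit with main steps alone, which leaves out both the step to homo dimer and the loss of partner, lands at 81.7% for maple, 4.9 percentage points above the flask. The maple flask's product is 0.384 M. The scheme writes the product step one way, yet maple's end quotient reads 0.686 L mol⁻¹, above the frozen 0.664 L mol⁻¹ and oak's 0.627 L mol⁻¹ and below birch's 0.701 L mol⁻¹.

The readings were computed with constants of no real substance.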